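## Retrosynthetic overview

1. Aryl ester C–O bond: Mitsunobu inversion of the 4-epimeric secondary alcohol with unprotected vanillic acid, itself made from catechol by mono-O-methylation and Kolbe–Schmitt carboxylation.
2. Seven-membered enone: one-carbon ring expansion of a trans-fused 2-methylcyclohex-2-enone by an alkenyl 1,2-shift onto a diazo-derived carbon.
3. That cyclohexenone: intramolecular aldol condensation of an ethyl ketone (unmasked vinylsilane) onto an α-hydroxy aldehyde (unmasked acetal).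
4. Tertiary carbinol: isopropyl addition to the cyclopentanone. The three centres before it: Cu-catalysed enantioselective conjugate addition of a silyl-alkenylalane to 3-methylcyclopent-2-enone with aldol trapping.
5. Ring order: cyclopentane (bought) → six-membered ring (aldol condensation) → seven-membered ring (ring expansion).

Assumption: the configuration is read literally from the SMILES, i.e. (3R,3aS,4R,8aS), trans ring fusion, ester oxygen cis to the angular methyl and to the tertiary OH; 2,2-dimethoxyacetaldehyde is used anhydrous.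

## Route

Step 1
Reactants: 1 benzene-1,2-diol (catechol)
Product: 2 2-methoxyphenol (guaiacol)
Conditions: MeI (1.0 equiv), K2CO3 (1.0 equiv), acetone, reflux
Reagents that add atoms: iodomethane, CI
Why: Williamson ether synthesis on the mono-phenoxide; one equivalent of MeI and a weak base stop at mono-methylation (a little veratrole is removed by base extraction); no stereocentre.

Step 2
Reactants: 2 2-methoxyphenol
Product: 3 4-hydroxy-3-methoxybenzoic acid (vanillic acid)
Conditions: KOH (1 equiv), dry salt; CO2 (20 bar), 220 °C; aq. HCl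
Reagents that add atoms: carbon dioxide, O=C=O
Why: Kolbe–Schmitt carboxylation; the potassium phenoxide above 200 °C gives the thermodynamic para-hydroxy carboxylate (the ortho salt isomerises), so CO2 enters para to the OH; no stereocentre.

Step 3
Reactants: 4 3-methylcyclopent-2-en-1-one; 5 trimethyl(prop-1-yn-1-yl)silane; 6 2,2-dimethoxyacetaldehyde
Product: 9 (2S,3S)-2-[(1R)-1-hydroxy-2,2-dimethoxyethyl]-3-methyl-3-[(1E)-1-(trimethylsilyl)prop-1-en-1-yl]cyclopentan-1-one, via alkenylalane 7 (not isolated), via aluminium enolate 8 (not isolated)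
Conditions: 5, i-Bu2AlH, hexanes, 55 °C; then 4, chiral sulfonate-NHC·Ag complex (2.5 mol %, enantiomer giving the 3S adduct), Cu(OTf)2 (5 mol %), THF, −30 °C; then 6, −78 → −20 °C; aq. Rochelle salt
Reagents that add atoms: none
Why: Tandem Cu-catalysed asymmetric conjugate addition–aldol: hydroalumination puts Al on the silicon-bearing carbon, the chiral NHC–Cu catalyst transfers the alkenyl group to one enone face and sets the quaternary C-3 (S), and the aluminium enolate adds to the aldehyde on the ring face trans to the bulky silylalkenyl group (sets C-2) through a chair Zimmerman–Traxler transition state of the ring (E)-enolate (anti aldol, carbinol centre R).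

Step 4
Reactants: 9 (2S,3S)-2-[(1R)-1-hydroxy-2,2-dimethoxyethyl]-3-methyl-3-[(1E)-1-(trimethylsilyl)prop-1-en-1-yl]cyclopentan-1-one
Product: 10 (1R,2S,3S)-2-[(1R)-1-hydroxy-2,2-dimethoxyethyl]-3-methyl-1-(propan-2-yl)-3-[(1E)-1-(trimethylsilyl)prop-1-en-1-yl]cyclopentan-1-ol
Conditions: i-PrLi (2.5 equiv), CeCl3, THF, −78 °C; H2O work-up
Reagents that add atoms: isopropyllithium, [Li]C(C)C
Why: Organocerium 1,2-addition (suppresses enolisation and retro-aldol of the hindered β-alkoxy ketone); the nucleophile enters the cyclopentanone face trans to the adjacent C-2 side chain and anti to the C-3 methyl, so the new OH is cis to that side chain (C-1 R).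

Step 5
Reactants: 10 (1R,2S,3S)-2-[(1R)-1-hydroxy-2,2-dimethoxyethyl]-3-methyl-1-(propan-2-yl)-3-[(1E)-1-(trimethylsilyl)prop-1-en-1-yl]cyclopentan-1-ol
Product: 13 (1R,3aS,7S,7aS)-1,7-dihydroxy-3a,5-dimethyl-1-(propan-2-yl)-1,2,3,3a,7,7a-hexahydro-4H-inden-4-one, via epoxysilane 11 (not isolated), via keto aldehyde 12 (not isolated)
Conditions: m-CPBA, CH2Cl2, 0 °C; then p-TsOH·H2O, THF/H2O, 50 °C
Reagents that add atoms: 3-chloroperoxybenzoic acid, OOC(=O)c1cccc(Cl)c1
Why: Prilezhaev epoxidation of the vinylsilane, acid-mediated epoxysilane-to-ketone conversion (carbonyl at the former C–Si carbon), acetal hydrolysis and intramolecular aldol condensation of the only enolisable α-carbon of the new ethyl ketone onto the aldehyde close the trans-fused cyclohexenone; no stereocentre is formed and the existing ones are kept (the α-hydroxy aldehyde is stored as its five-ring lactol with the tertiary OH until it condenses).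

Step 6
Reactants: 13 (1R,3aS,7S,7aS)-1,7-dihydroxy-3a,5-dimethyl-1-(propan-2-yl)-1,2,3,3a,7,7a-hexahydro-4H-inden-4-one
Product: 15 (3R,3aS,4S,8aS)-3,4-dihydroxy-6,8a-dimethyl-3-(propan-2-yl)-2,3,3a,4,5,8a-hexahydroazulen-8(1H)-one, via silyl ketone 14 (not isolated)
Conditions: Me3Al (3.5 equiv), TMSCHN2 (2 equiv), CH2Cl2, −78 → −20 °C; then K2CO3, MeOH, 0 °C → rt
Reagents that add atoms: (trimethylsilyl)diazomethane, C[Si](C)(C)C=[N+]=[N-]
Why: Proposed new method: Lewis-acid-promoted diazoalkane ring expansion of a cyclic enone by alkenyl 1,2-shift with desilylative enone transposition — Me3Al (which also masks both OH groups as aluminium alkoxides) activates the C-4 carbonyl for attack by TMSCHN2, in the betaine only the alkenyl carbon can align anti to the C–N2+ bond (the neopentyl quaternary carbon is sterically excluded and the alkenyl group migrates with π-assistance), loss of N2 gives the α-silyl β,γ-enone 14 (an allylsilane), and methanolysis of the C–Si bond with base equilibration gives the conjugated 3-methylcyclohept-2-enone without touching any stereocentre; closest known reaction type: Me3Al- or BF3-promoted TMSCHN2 homologation of saturated cycloalkanones (Tiffeneau–Demjanov type, less substituted carbon migrates).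

Step 7
Reactants: 15 (3R,3aS,4S,8aS)-3,4-dihydroxy-6,8a-dimethyl-3-(propan-2-yl)-2,3,3a,4,5,8a-hexahydroazulen-8(1H)-one; 3 4-hydroxy-3-methoxybenzoic acid
Product: 16 (3R,3aS,4R,8aS)-3-hydroxy-6,8a-dimethyl-8-oxo-3-(propan-2-yl)-1,2,3,3a,4,5,8,8a-octahydroazulen-4-yl 4-hydroxy-3-methoxybenzoate
Conditions: PPh3, DIAD, THF, 0 °C → rt
Reagents that add atoms: none
Why: Mitsunobu esterification: the secondary alcohol is activated as its alkoxyphosphonium salt and displaced by the carboxylate in an SN2 step with inversion (4S alcohol → 4R ester, now cis to the angular methyl and the tertiary OH); the carboxylic acid (pKa ≈ 4.5) is the pronucleophile rather than the phenol (pKa ≈ 9) and the tertiary alcohol is not activated.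

## Compound list

1 | benzene-1,2-diol (catechol) | Oc1ccccc1O | starting material
2 | 2-methoxyphenol (guaiacol) | COc1ccccc1O | intermediate
3 | 4-hydroxy-3-methoxybenzoic acid (vanillic acid) | COc1cc(C(=O)O)ccc1O | intermediate
4 | 3-methylcyclopent-2-en-1-one | CC1=CC(=O)CC1 | starting material
5 | trimethyl(prop-1-yn-1-yl)silane | CC#C[Si](C)(C)C | starting material
6 | 2,2-dimethoxyacetaldehyde | COC(OC)C=O | starting material
7 | bis(2-methylpropyl)[(1E)-1-(trimethylsilyl)prop-1-en-1-yl]alumane | C/C=C(/[Si](C)(C)C)[Al](CC(C)C)CC(C)C | intermediate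
8 | bis(2-methylpropyl)({(3S)-3-methyl-3-[(1E)-1-(trimethylsilyl)prop-1-en-1-yl]cyclopent-1-en-1-yl}oxy)alumane | CC(C)C[Al](CC(C)C)OC1=C[C@@](C)(/C(=C\C)[Si](C)(C)C)CC1 | intermediate
9 | (2S,3S)-2-[(1R)-1-hydroxy-2,2-dimethoxyethyl]-3-methyl-3-[(1E)-1-(trimethylsilyl)prop-1-en-1-yl]cyclopentan-1-one | O=C1CC[C@](C)(/C(=C\C)[Si](C)(C)C)[C@H]1[C@@H](O)C(OC)OC | intermediate
10 | (1R,2S,3S)-2-[(1R)-1-hydroxy-2,2-dimethoxyethyl]-3-methyl-1-(propan-2-yl)-3-[(1E)-1-(trimethylsilyl)prop-1-en-1-yl]cyclopentan-1-ol | CC(C)[C@]1(O)CC[C@](C)(/C(=C\C)[Si](C)(C)C)[C@H]1[C@@H](O)C(OC)OC | intermediate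
11 | (1R,2S,3S)-2-[(1R)-1-hydroxy-2,2-dimethoxyethyl]-3-methyl-3-[3-methyl-2-(trimethylsilyl)oxiran-2-yl]-1-(propan-2-yl)cyclopentan-1-ol (both epoxide faces, they converge) | CC(C)[C@]1(O)CC[C@](C)(C2(OC2C)[Si](C)(C)C)[C@H]1[C@@H](O)C(OC)OC | intermediate
12 | (2R)-2-hydroxy-2-[(1S,2R,5S)-2-hydroxy-5-methyl-5-propanoyl-2-(propan-2-yl)cyclopentyl]acetaldehyde (in equilibrium with its lactol) | CC(C)[C@]1(O)CC[C@](C)(C(=O)CC)[C@H]1[C@@H](O)C=O | intermediate
13 | (1R,3aS,7S,7aS)-1,7-dihydroxy-3a,5-dimethyl-1-(propan-2-yl)-1,2,3,3a,7,7a-hexahydro-4H-inden-4-one | CC(C)[C@]1(O)CC[C@]2(C)C(=O)C(C)=C[C@H](O)[C@@H]12 | intermediate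
14 | (3R,3aS,4S,8aS)-3,4-dihydroxy-6,8a-dimethyl-3-(propan-2-yl)-7-(trimethylsilyl)-2,3,3a,4,7,8a-hexahydroazulen-8(1H)-one (C-7 epimers) | CC(C)[C@]1(O)CC[C@]2(C)C(=O)C([Si](C)(C)C)C(C)=C[C@H](O)[C@@H]12 | intermediate
15 | (3R,3aS,4S,8aS)-3,4-dihydroxy-6,8a-dimethyl-3-(propan-2-yl)-2,3,3a,4,5,8a-hexahydroazulen-8(1H)-one | CC(C)[C@]1(O)CC[C@]2(C)C(=O)C=C(C)C[C@H](O)[C@@H]12 | intermediate
16 | (3R,3aS,4R,8aS)-3-hydroxy-6,8a-dimethyl-8-oxo-3-(propan-2-yl)-1,2,3,3a,4,5,8,8a-octahydroazulen-4-yl 4-hydroxy-3-methoxybenzoate | COc1cc(C(=O)O[C@@H]2CC(C)=CC(=O)[C@@]3(C)CC[C@@](O)(C(C)C)[C@H]23)ccc1O | target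

## Step count and risk

Total steps: 7. Longest linear sequence: 5 (steps 3–7).

**Step 6 (the proposed new ring expansion).** TMSCHN2 may add to the enone C=C (pyrazoline) instead of the neopentyl carbonyl, or the addition may be too slow. The fallback uses known chemistry (Ito–Saegusa-type cyclopropanol ring expansion), sets out from 13 and comes back at 15. Dissolving-metal reduction of the enone (Li, NH3/THF, −78 °C) and trapping of the regiodefined enolate and both alkoxides with TMSCl/Et3N gives the tris(trimethylsilyl) enol ether F1. Et2Zn/CH2I2 (CH2Cl2, 0 °C) cyclopropanates the enol ether to the siloxycyclopropane F2. FeCl3 (DMF, 0 °C, aq. HCl work-up) cleaves the ring-fusion bond of the cyclopropanol and chlorinates the tertiary radical, giving the ring-expanded β-chloro ketone F3 with the silyl ethers lost. NaOAc (MeOH, reflux) eliminates HCl to 15.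

**Step 7 (Mitsunobu inversion).** The carbinol carbon sits next to a CH flanked by two fully substituted carbons, and E2 elimination to the conjugated dienone can compete. The fallback sets out from 15 and comes back at 16. Dess–Martin periodinane (CH2Cl2) oxidises the secondary alcohol to the hydroxy dione F4. Et2BOMe/NaBH4 (THF/MeOH, −78 °C) reduces the boron chelate formed with the tertiary OH from outside and gives the syn-1,3-diol, the 4-epimeric diol F5. EDC·HCl/DMAP esterification (retention) with 4-(acetyloxy)-3-methoxybenzoic acid F6 (from 3, Ac2O, pyridine) gives the acetate-protected ester F7. Hydrazine acetate (DMF, rt) removes only the aryl acetate and gives 16.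

**Step 3 (three-component coupling).** The internal silyl-alkenylalane is bulkier than the parent vinyl reagent, and trapping of the aluminium enolate by the aldehyde may give low yield or poor selectivity at the carbinol centre. The fallback sets out from 4 with alane 7 and comes back at 9. The conjugate addition is run as before, but the enolate is silylated (TMSOTf, Et3N) and isolated as the silyl enol ether F8. A Mukaiyama aldol addition of F8 to 6 (BF3·OEt2, CH2Cl2, −78 °C, open transition state, aqueous work-up) then gives 9.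

## Further compounds

F1 | step 6 | 3a,5-dimethyl-1-(propan-2-yl)-1,4,7-tris[(trimethylsilyl)oxy]-2,3,3a,6,7,7a-hexahydro-1H-indene (ring stereocentres as in 13) | CC(C)[C@]1(O[Si](C)(C)C)CC[C@]2(C)C(O[Si](C)(C)C)=C(C)C[C@H](O[Si](C)(C)C)[C@@H]12
F2 | step 6 | 4,5-methylene adduct of F1 (1-siloxybicyclo[4.1.0]heptane unit, cyclopropane epimers) | CC(C)[C@]1(O[Si](C)(C)C)CC[C@]2(C)C3(O[Si](C)(C)C)CC3(C)C[C@H](O[Si](C)(C)C)[C@@H]12
F3 | step 6 | (3R,3aS,4S,8aS)-6-chloro-3,4-dihydroxy-6,8a-dimethyl-3-(propan-2-yl)octahydroazulen-8(1H)-one (C-6 epimers) | CC(C)[C@]1(O)CC[C@]2(C)C(=O)CC(C)(Cl)C[C@H](O)[C@@H]12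
F4 | step 7 | (3R,3aR,8aS)-3-hydroxy-6,8a-dimethyl-3-(propan-2-yl)-1,2,3,3a,5,8a-hexahydroazulene-4,8-dione | CC(C)[C@]1(O)CC[C@]2(C)C(=O)C=C(C)CC(=O)[C@@H]12
F5 | step 7 | (3R,3aS,4R,8aS)-3,4-dihydroxy-6,8a-dimethyl-3-(propan-2-yl)-2,3,3a,4,5,8a-hexahydroazulen-8(1H)-one | CC(C)[C@]1(O)CC[C@]2(C)C(=O)C=C(C)C[C@@H](O)[C@@H]12
F6 | step 7 | 4-(acetyloxy)-3-methoxybenzoic acid | CC(=O)Oc1ccc(C(=O)O)cc1OC
F7 | step 7 | (3R,3aS,4R,8aS)-3-hydroxy-6,8a-dimethyl-8-oxo-3-(propan-2-yl)-1,2,3,3a,4,5,8,8a-octahydroazulen-4-yl 4-(acetyloxy)-3-methoxybenzoate | COc1cc(C(=O)O[C@@H]2CC(C)=CC(=O)[C@@]3(C)CC[C@@](O)(C(C)C)[C@H]23)ccc1OC(C)=O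
F8 | step 3 | trimethyl({(3S)-3-methyl-3-[(1E)-1-(trimethylsilyl)prop-1-en-1-yl]cyclopent-1-en-1-yl}oxy)silane | C[Si](C)(C)OC1=C[C@@](C)(/C(=C\C)[Si](C)(C)C)CC1
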